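**Plan**
1. Retrosynthesis (isocoumarin numbering, side chain C1'–C11'): cut the two aryl O–CH3 bonds and the lactone C1–O2 bond, then the arene bonds C4a–C5 and C8–C8a, then C4–C4a, then C4'–C5'.
2. Enabling feature: C5–C8 of the resorcinol ring, with oxygens on C6 and C8, map onto 1,3-dimethoxycyclohexa-1,3-diene; C4a, C8a and C1 map onto an alk-2-ynoate that already carries C4, C3 and the whole side chain.
3. Forward: the chain is joined first (Grignard opening of (S)-1,2-epoxyheptane, terminal epoxide, propiolate alkynylation), then the benzene ring forms by Diels–Alder/retro-Diels–Alder with loss of ethylene, then the lactone ring closes, then the phenols are freed.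
4. Stereochemistry: C6' (S) comes from hydrolytic kinetic resolution of racemic 1,2-epoxyheptane; C3 (R) comes from a second, catalyst-controlled hydrolytic kinetic resolution of the terminal epoxide. Both centers are then carried as C–O bonds that are never broken.

Key step: step 8

Assumption: the (S,S)- and (R,R)-salen cobalt acetate catalysts are taken to leave the (S)- and (R)-alkyloxirane unreacted, respectively, as is general for unfunctionalised terminal epoxides (salen = N,N'-bis(3,5-di-tert-butylsalicylidene)cyclohexane-1,2-diamine dianion).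

**Step 1**
Reactants: 1 racemic 2-pentyloxirane (1,2-epoxyheptane)
Product: 2 (2S)-2-pentyloxirane
Conditions: (S,S)-(salen)Co(OAc) (0.5 mol%, trivalent cobalt, made from divalent (S,S)-(salen)Co with AcOH/air), H2O (0.55 equiv), neat, 0 °C to rt; distillation
Reagents that add atoms: none
Why: Jacobsen hydrolytic kinetic resolution: the (S,S) catalyst hydrates the R epoxide much faster, so the S epoxide should be recovered in high enantiomeric purity, which fixes C6' of the target.

**Step 2**
Reactants: 2 (2S)-2-pentyloxirane; 3 6-bromohex-1-ene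
Product: 5 (8S)-tridec-1-en-8-ol, via hex-5-enylmagnesium bromide 4 (not isolated)
Conditions: 3, Mg, THF, rt to 40 °C; then CuI (10 mol%), 2, THF, −30 to 0 °C; 1 M HCl quench
Reagents that add atoms: none
Why: Copper-catalysed Grignard opening of a terminal epoxide is an SN2 attack at the unsubstituted carbon, so the carbinol center is not touched and keeps its S configuration.

**Step 3**
Reactants: 5 (8S)-tridec-1-en-8-ol
Product: 6 tert-butyldimethyl[(8S)-tridec-1-en-8-yloxy]silane
Conditions: TBSCl, imidazole, DMF, rt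
Reagents that add atoms: tert-butyldimethylsilyl chloride, C[Si](C)(Cl)C(C)(C)C
Why: Standard imidazole-mediated silylation of a secondary alcohol gives an ether that tolerates peracid, BF3·OEt2 at −78 °C and prolonged heating.

**Step 4**
Reactants: 6 tert-butyldimethyl[(8S)-tridec-1-en-8-yloxy]silane
Product: 7 2-[(6S)-6-(tert-butyldimethylsilyloxy)undecyl]oxirane as a mixture of both epimers at the oxirane carbon
Conditions: mCPBA, NaHCO3, CH2Cl2, 0 °C to rt
Reagents that add atoms: 3-chloroperoxybenzoic acid, O=C(OO)c1cccc(Cl)c1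
Why: Prilezhaev epoxidation of the terminal alkene; the remote stereocenter exerts no facial control, so both epimers are expected in about equal amounts and are sorted in step 5.

**Step 5**
Reactants: 7 2-[(6S)-6-(tert-butyldimethylsilyloxy)undecyl]oxirane (epimer mixture)
Product: 8 (2R)-2-[(6S)-6-(tert-butyldimethylsilyloxy)undecyl]oxirane
Conditions: (R,R)-(salen)Co(OAc) (1 mol%, trivalent cobalt), H2O (0.55 equiv), THF, 0 °C to rt; chromatography
Reagents that add atoms: none
Why: Second hydrolytic kinetic resolution under catalyst control: the (R,R) catalyst should hydrate the 2S epimer and leave the 2R epoxide, which sets C3 of the target; by design at most half of the material is carried on.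

**Step 6**
Reactants: 8 (2R)-2-[(6S)-6-(tert-butyldimethylsilyloxy)undecyl]oxirane; 9 methyl propiolate
Product: 11 methyl (5R,11S)-11-(tert-butyldimethylsilyloxy)-5-hydroxyhexadec-2-ynoate, via methyl 3-lithiopropiolate 10 (not isolated)
Conditions: 9, n-BuLi, THF, −78 °C; BF3·OEt2, then 8, −78 °C; water quench at −78 °C
Reagents that add atoms: none
Why: Yamaguchi–Hirao alkynylation: the BF3-activated epoxide is opened at its terminal carbon by the lithium alkynide, forming C4–C4a without touching the carbinol center, which stays R.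

**Step 7**
Reactants: 11 methyl (5R,11S)-11-(tert-butyldimethylsilyloxy)-5-hydroxyhexadec-2-ynoate
Product: 12 methyl (5R,11S)-5,11-bis(tert-butyldimethylsilyloxy)hexadec-2-ynoate
Conditions: TBSOTf, 2,6-lutidine, CH2Cl2, −78 to 0 °C
Reagents that add atoms: tert-butyldimethylsilyl trifluoromethanesulfonate, CC(C)(C)[Si](C)(C)OS(=O)(=O)C(F)(F)F
Why: Silylation with a silyl triflate and a hindered, non-nucleophilic base protects the hydroxyl without conjugate addition to the ynoate and blocks oxa-Michael or lactonisation pathways during the hot step that follows.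

**Step 8**
Reactants: 12 methyl (5R,11S)-5,11-bis(tert-butyldimethylsilyloxy)hexadec-2-ynoate; 13 1,5-dimethoxycyclohexa-1,4-diene
Product: 16 methyl 2-[(2R,8S)-2,8-bis(tert-butyldimethylsilyloxy)tridecyl]-4,6-dimethoxybenzoate, via 1,3-dimethoxycyclohexa-1,3-diene 14 (not isolated), via bicyclo[2.2.2]octadiene adduct 15 (not isolated)
Conditions: 13 (4 equiv), dichloromaleic anhydride (2 mol%), neat, sealed tube, 185 °C
Reagents that add atoms: none
Why: Under heat and a trace of dichloromaleic anhydride the skipped diene 13 equilibrates to the conjugated diene 14, which adds as the electron-rich four-π component across the electron-poor triple bond of 12 in a concerted, asynchronous [4+2] cycloaddition that forms C4a–C5 and C8–C8a. The bicyclo[2.2.2]octadiene 15 then expels its ethano bridge as ethylene in a retro-[4+2] driven by aromatisation; this is the Alder–Rickert reaction, and the closest known case is the reaction of 1,3-dimethoxycyclohexadienes with alk-2-ynoates to give 6-alkyl-2,4-dimethoxybenzoates. The benzene ring is closed by intermolecular cycloaddition, two bonds at once, and reaches the aromatic oxidation level without an oxidant. No stereocenter is created for the product: the two bridgehead centers of 15 vanish on aromatisation, and C2' and C8' of the chain lie outside the reacting π system and pass through as silyl ethers. The step needs regioselectivity, and both methoxy groups secure it by making the unsubstituted diene terminus the nucleophilic one, so that it bonds to the β carbon of the ynoate and the ester ends up between a methoxy group and the side chain.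

**Step 9**
Reactants: 16 methyl 2-[(2R,8S)-2,8-bis(tert-butyldimethylsilyloxy)tridecyl]-4,6-dimethoxybenzoate
Product: 18 (3R)-3-[(6S)-6-hydroxyundecyl]-6,8-dimethoxy-3,4-dihydro-1H-isochromen-1-one, via diol ester 17 (not isolated)
Conditions: p-TsOH·H2O (0.3 equiv), MeOH, 40 °C; then evaporate, PhMe, 80 °C
Reagents that add atoms: none
Why: Acid methanolysis removes both silyl ethers, and acid-catalysed intramolecular transesterification by the C2' hydroxyl closes the six-membered lactone; the C3–O bond is not broken, so C3 stays R, and the remote C8' hydroxyl cannot reach the ester.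

**Step 10**
Reactants: 18 (3R)-3-[(6S)-6-hydroxyundecyl]-6,8-dimethoxy-3,4-dihydro-1H-isochromen-1-one
Product: 19 (3R)-6,8-dihydroxy-3-[(6S)-6-hydroxyundecyl]-3,4-dihydro-1H-isochromen-1-one
Conditions: BBr3 (5 equiv), CH2Cl2, −78 °C to rt; ice-water quench
Reagents that add atoms: none
Why: Lewis-acid cleavage of aryl methyl ethers with BBr3 is routine for 6,8-dimethoxy-3,4-dihydroisocoumarins, the C8 ether being assisted by chelation to the lactone carbonyl; the secondary alcohol is held as a borate ester and is returned on hydrolysis.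

**Compound list**
1 | racemic 2-pentyloxirane (1,2-epoxyheptane) | CCCCCC1CO1 | starting material
2 | (2S)-2-pentyloxirane | CCCCC[C@H]1CO1 | intermediate
3 | 6-bromohex-1-ene | C=CCCCCBr | starting material
4 | hex-5-enylmagnesium bromide | C=CCCCC[Mg]Br | intermediate
5 | (8S)-tridec-1-en-8-ol | CCCCC[C@H](O)CCCCCC=C | intermediate
6 | tert-butyldimethyl[(8S)-tridec-1-en-8-yloxy]silane | CCCCC[C@H](O[Si](C)(C)C(C)(C)C)CCCCCC=C | intermediate
7 | 2-[(6S)-6-(tert-butyldimethylsilyloxy)undecyl]oxirane, both epimers at the oxirane carbon | CCCCC[C@H](O[Si](C)(C)C(C)(C)C)CCCCCC1CO1 | intermediate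
8 | (2R)-2-[(6S)-6-(tert-butyldimethylsilyloxy)undecyl]oxirane | CCCCC[C@H](O[Si](C)(C)C(C)(C)C)CCCCC[C@@H]1CO1 | intermediate
9 | methyl propiolate | C#CC(=O)OC | starting material
10 | methyl 3-lithiopropiolate | [Li]C#CC(=O)OC | intermediate
11 | methyl (5R,11S)-11-(tert-butyldimethylsilyloxy)-5-hydroxyhexadec-2-ynoate | CCCCC[C@H](O[Si](C)(C)C(C)(C)C)CCCCC[C@@H](O)CC#CC(=O)OC | intermediate
12 | methyl (5R,11S)-5,11-bis(tert-butyldimethylsilyloxy)hexadec-2-ynoate | CCCCC[C@H](O[Si](C)(C)C(C)(C)C)CCCCC[C@@H](O[Si](C)(C)C(C)(C)C)CC#CC(=O)OC | intermediate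
13 | 1,5-dimethoxycyclohexa-1,4-diene | COC1=CCC=C(OC)C1 | starting material
14 | 1,3-dimethoxycyclohexa-1,3-diene | COC1=CC(OC)=CCC1 | intermediate
15 | methyl 3-[(2R,8S)-2,8-bis(tert-butyldimethylsilyloxy)tridecyl]-1,5-dimethoxybicyclo[2.2.2]octa-2,5-diene-2-carboxylate, mixture of bridgehead diastereomers | CCCCC[C@H](O[Si](C)(C)C(C)(C)C)CCCCC[C@@H](O[Si](C)(C)C(C)(C)C)CC1=C(C(=O)OC)C2(OC)CCC1C(OC)=C2 | intermediate
16 | methyl 2-[(2R,8S)-2,8-bis(tert-butyldimethylsilyloxy)tridecyl]-4,6-dimethoxybenzoate | CCCCC[C@H](O[Si](C)(C)C(C)(C)C)CCCCC[C@@H](O[Si](C)(C)C(C)(C)C)Cc1cc(OC)cc(OC)c1C(=O)OC | intermediate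
17 | methyl 2-[(2R,8S)-2,8-dihydroxytridecyl]-4,6-dimethoxybenzoate | CCCCC[C@H](O)CCCCC[C@@H](O)Cc1cc(OC)cc(OC)c1C(=O)OC | intermediate
18 | (3R)-3-[(6S)-6-hydroxyundecyl]-6,8-dimethoxy-3,4-dihydro-1H-isochromen-1-one | CCCCC[C@H](O)CCCCC[C@@H]1Cc2cc(OC)cc(OC)c2C(=O)O1 | intermediate
19 | (3R)-6,8-dihydroxy-3-[(6S)-6-hydroxyundecyl]-3,4-dihydro-1H-isochromen-1-one | CCCCC[C@H](O)CCCCC[C@@H]1Cc2cc(O)cc(O)c2C(=O)O1 | target

**Totals**
Total step count: 10. Longest linear sequence: 10 steps (1 to 19); 3, 9 and 13 enter as purchased materials.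

**Steps most likely to fail**

Step 8. At 185 °C the diene may polymerise or fail to conjugate before it cycloadds, and the ynoate may lose silanol, so conversion to the arene may stay low. The fallback sets out from 8 and comes back at 18, building the arene from a ready-made ring instead of by cycloaddition. Commercial 3,5-dimethoxyphenylmagnesium chloride with CuI (10 mol%) in THF at −30 °C should open 8 at its terminal carbon to give (2R,8S)-8-(tert-butyldimethylsilyloxy)-1-(3,5-dimethoxyphenyl)tridecan-2-ol F1. NBS in MeCN at 0 °C should brominate the ring position next to the side chain and para to a methoxy group, giving (2R,8S)-1-(2-bromo-3,5-dimethoxyphenyl)-8-(tert-butyldimethylsilyloxy)tridecan-2-ol F2. Carbonylative lactonisation (Pd(OAc)2, 1,1'-bis(diphenylphosphino)ferrocene, CO, Et3N, DMF, 100 °C) should then close the lactone to (3R)-3-[(6S)-6-(tert-butyldimethylsilyloxy)undecyl]-6,8-dimethoxy-3,4-dihydro-1H-isochromen-1-one F3, and p-TsOH·H2O in MeOH removes the silyl group to give 18.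

Step 10. Cleavage of the non-chelated C6 methyl ether may stall, and longer exposure to BBr3 may replace the secondary hydroxyl by bromide or open the lactone. The fallback sets out from 12 and comes back at 19, using a diene whose oxygens carry labile silyl groups so that no demethylation is needed. 5,5-Dimethyl-1,3-bis(trimethylsilyloxy)cyclohexa-1,3-diene F4 (from dimedone, TMSOTf, Et3N) is heated neat with 12 at 150–170 °C. The adduct methyl 3-[(2R,8S)-2,8-bis(tert-butyldimethylsilyloxy)tridecyl]-7,7-dimethyl-1,5-bis(trimethylsilyloxy)bicyclo[2.2.2]octa-2,5-diene-2-carboxylate F5 should lose 2-methylpropene to give methyl 2-[(2R,8S)-2,8-bis(tert-butyldimethylsilyloxy)tridecyl]-4,6-bis(trimethylsilyloxy)benzoate F6. Methanolysis of the aryl silyl ethers gives methyl 2-[(2R,8S)-2,8-bis(tert-butyldimethylsilyloxy)tridecyl]-4,6-dihydroxybenzoate F7. p-TsOH·H2O in MeOH, then warm PhMe, removes the alkyl silyl groups through methyl 2-[(2R,8S)-2,8-dihydroxytridecyl]-4,6-dihydroxybenzoate F8 and lactonises it to 19.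

Step 6. The lithiated propiolate decomposes above about −70 °C and the BF3-activated epoxide may rearrange before it is attacked, so the alkynylation may give little product. The fallback sets out from 8 and comes back at 12, bringing in the three carbons as acetylene plus a C1 electrophile. LiC≡CH·H2NCH2CH2NH2 in DMSO at rt should open 8 to (4R,10S)-10-(tert-butyldimethylsilyloxy)pentadec-1-yn-4-ol F9. TBSOTf and 2,6-lutidine give (4R,10S)-4,10-bis(tert-butyldimethylsilyloxy)pentadec-1-yne F10. n-BuLi in THF at −78 °C forms [(4R,10S)-4,10-bis(tert-butyldimethylsilyloxy)pentadec-1-yn-1-yl]lithium F11, which is trapped with methyl chloroformate to give 12.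

**Further compounds**
F1 | step 8 | (2R,8S)-8-(tert-butyldimethylsilyloxy)-1-(3,5-dimethoxyphenyl)tridecan-2-ol | CCCCC[C@H](O[Si](C)(C)C(C)(C)C)CCCCC[C@@H](O)Cc1cc(OC)cc(OC)c1
F2 | step 8 | (2R,8S)-1-(2-bromo-3,5-dimethoxyphenyl)-8-(tert-butyldimethylsilyloxy)tridecan-2-ol | CCCCC[C@H](O[Si](C)(C)C(C)(C)C)CCCCC[C@@H](O)Cc1cc(OC)cc(OC)c1Br
F3 | step 8 | (3R)-3-[(6S)-6-(tert-butyldimethylsilyloxy)undecyl]-6,8-dimethoxy-3,4-dihydro-1H-isochromen-1-one | CCCCC[C@H](O[Si](C)(C)C(C)(C)C)CCCCC[C@@H]1Cc2cc(OC)cc(OC)c2C(=O)O1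
F4 | step 10 | 5,5-dimethyl-1,3-bis(trimethylsilyloxy)cyclohexa-1,3-diene | C[Si](C)(C)OC1=CC(O[Si](C)(C)C)=CC(C)(C)C1
F5 | step 10 | methyl 3-[(2R,8S)-2,8-bis(tert-butyldimethylsilyloxy)tridecyl]-7,7-dimethyl-1,5-bis(trimethylsilyloxy)bicyclo[2.2.2]octa-2,5-diene-2-carboxylate | CCCCC[C@H](O[Si](C)(C)C(C)(C)C)CCCCC[C@@H](O[Si](C)(C)C(C)(C)C)CC1=C(C(=O)OC)C2(O[Si](C)(C)C)CC(C)(C)C1C(O[Si](C)(C)C)=C2
F6 | step 10 | methyl 2-[(2R,8S)-2,8-bis(tert-butyldimethylsilyloxy)tridecyl]-4,6-bis(trimethylsilyloxy)benzoate | CCCCC[C@H](O[Si](C)(C)C(C)(C)C)CCCCC[C@@H](O[Si](C)(C)C(C)(C)C)Cc1cc(O[Si](C)(C)C)cc(O[Si](C)(C)C)c1C(=O)OC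
F7 | step 10 | methyl 2-[(2R,8S)-2,8-bis(tert-butyldimethylsilyloxy)tridecyl]-4,6-dihydroxybenzoate | CCCCC[C@H](O[Si](C)(C)C(C)(C)C)CCCCC[C@@H](O[Si](C)(C)C(C)(C)C)Cc1cc(O)cc(O)c1C(=O)OC
F8 | step 10 | methyl 2-[(2R,8S)-2,8-dihydroxytridecyl]-4,6-dihydroxybenzoate | CCCCC[C@H](O)CCCCC[C@@H](O)Cc1cc(O)cc(O)c1C(=O)OC
F9 | step 6 | (4R,10S)-10-(tert-butyldimethylsilyloxy)pentadec-1-yn-4-ol | CCCCC[C@H](O[Si](C)(C)C(C)(C)C)CCCCC[C@@H](O)CC#C
F10 | step 6 | (4R,10S)-4,10-bis(tert-butyldimethylsilyloxy)pentadec-1-yne | CCCCC[C@H](O[Si](C)(C)C(C)(C)C)CCCCC[C@@H](O[Si](C)(C)C(C)(C)C)CC#C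
F11 | step 6 | [(4R,10S)-4,10-bis(tert-butyldimethylsilyloxy)pentadec-1-yn-1-yl]lithium | CCCCC[C@H](O[Si](C)(C)C(C)(C)C)CCCCC[C@@H](O[Si](C)(C)C(C)(C)C)CC#C[Li]
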